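The route rests on opening the seven-membered depsidone ring at its lactone carbonyl. This single carbon joins C-6 of the chromene-fused ring A, which lies between the 5-oxygen and the diaryl ether oxygen, to the ring-B oxygen ortho to the prenyl group, and is therefore supplied as carbon monoxide. One palladium-catalysed carbonylation forges the aryl–C(=O) and C(=O)–O bonds and closes the dioxepinone ring. Its precursor is a diaryl ether with iodine at ring-A C-6, MOM ethers on the two other phenols, and a free ring-B phenol that an aromatic Claisen rearrangement unveils while delivering the carbon chain of the prenyl group.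

Key step: step 11

Remarks on the chemistry
- The target has no stereocentre, so no enantiocontrol is needed.
- Ring A is the chromene benzo ring (chromene numbering O1, C2 … C8a). Ring B is the prenylated ring.
- Catalyst-bound species of the copper, ruthenium and palladium cycles are described in the Why lines and are not numbered. Numbers are given to species formed in separate stages of a one-pot operation.
- Assumption: 5-bromoresorcinol and 6-bromovanillin are purchased.

Step 1
Reactants: 1 5-bromoresorcinol; 2 3-methylbut-2-enal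
Product: 3 7-bromo-2,2-dimethyl-2H-chromen-5-ol
Conditions: 2 (1.3 equiv), ethylenediammonium diacetate (10 mol%), toluene, 110 °C
Reagents that add atoms: 3-methylbut-2-enal (compound 2), CC(C)=CC=O
Why: Amine-catalysed condensation of the enal at C-2 of the resorcinol (the carbon between the two hydroxyls, the usual site for 5-substituted resorcinols) gives an ortho-quinone methide that closes by oxa-6π electrocyclisation (formal [3+3] chromene annulation), and the remaining, now isolated phenol should not annulate a second time.

Step 2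
Reactants: 3 7-bromo-2,2-dimethyl-2H-chromen-5-ol
Product: 4 7-bromo-5-(methoxymethoxy)-2,2-dimethyl-2H-chromene
Conditions: MOMCl, i-Pr2NEt, CH2Cl2, 0 °C → rt
Reagents that add atoms: chloromethyl methyl ether, COCCl
Why: O-Alkylation of the phenol with the chloromethyl ether under amine base (MOM protection) masks the ring-A hydroxyl for the copper step and supplies the acetal that later directs metalation.

Step 3
Reactants: 5 6-bromovanillin (2-bromo-4-hydroxy-5-methoxybenzaldehyde)
Product: 6 2-bromo-5-methoxy-4-(methoxymethoxy)benzaldehyde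
Conditions: MOMCl, i-Pr2NEt, CH2Cl2, 0 °C → rt
Reagents that add atoms: chloromethyl methyl ether, COCCl
Why: The same MOM protection applies to this phenol, which is acidic enough (para to the formyl group) to be alkylated cleanly with a hindered amine base.

Step 4
Reactants: 6 2-bromo-5-methoxy-4-(methoxymethoxy)benzaldehyde
Product: 8 2-bromo-5-methoxy-4-(methoxymethoxy)phenol, via aryl formate 7 (not isolated)
Conditions: mCPBA, NaHCO3, CH2Cl2, 0 °C → rt; then K2CO3 (cat.), MeOH, rt
Reagents that add atoms: meta-chloroperbenzoic acid, OOC(=O)c1cccc(Cl)c1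
Why: Baeyer–Villiger (Dakin-type) oxidation, in which the electron-rich aryl group with its para acetal oxygen migrates in the Criegee intermediate to give the formate, which carbonate-catalysed methanolysis cleaves to the phenol while the bicarbonate buffer protects the acetal.

Step 5
Reactants: 8 2-bromo-5-methoxy-4-(methoxymethoxy)phenol; 9 allyl bromide
Product: 10 1-bromo-4-methoxy-5-(methoxymethoxy)-2-(prop-2-enyloxy)benzene
Conditions: allyl bromide, K2CO3, acetone, reflux
Reagents that add atoms: allyl bromide (compound 9), C=CCBr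
Why: Williamson etherification of the phenoxide with the reactive allylic bromide, the allyl group serving as protection here and as the prenyl precursor later.

Step 6
Reactants: 10 1-bromo-4-methoxy-5-(methoxymethoxy)-2-(prop-2-enyloxy)benzene
Product: 13 4-methoxy-5-(methoxymethoxy)-2-(prop-2-enyloxy)phenol, via aryllithium 11 (not isolated), via lithium arylborate 12 (not isolated)
Conditions: n-BuLi, THF, −78 °C; B(OMe)3, −78 → 0 °C; then H2O2, aq. NaOH, 0 °C
Reagents that add atoms: hydrogen peroxide, OO
Why: Bromine–lithium exchange at −78 °C (too cold for the ortho-allyloxy aryllithium to cyclise or for the acetal to direct deprotonation), borylation and oxidative 1,2-aryl shift from boron to oxygen with alkaline peroxide, which leaves the unactivated alkene alone, convert C–Br into C–OH.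

Step 7
Reactants: 4 7-bromo-5-(methoxymethoxy)-2,2-dimethyl-2H-chromene; 13 4-methoxy-5-(methoxymethoxy)-2-(prop-2-enyloxy)phenol
Product: 14 7-[4-methoxy-5-(methoxymethoxy)-2-(prop-2-enyloxy)phenoxy]-5-(methoxymethoxy)-2,2-dimethyl-2H-chromene
Conditions: CuI (10 mol%), N,N-dimethylglycine·HCl (30 mol%), Cs2CO3, 1,4-dioxane, 95 °C
Reagents that add atoms: none
Why: Ullmann-type copper-catalysed diaryl ether synthesis with the favourable polarity, an unhindered aryl bromide bearing two meta oxygen substituents and an electron-rich phenoxide, under conditions to which the acetals, the allyl ether and the chromene are inert.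

Step 8
Reactants: 14 7-[4-methoxy-5-(methoxymethoxy)-2-(prop-2-enyloxy)phenoxy]-5-(methoxymethoxy)-2,2-dimethyl-2H-chromene
Product: 15 3-methoxy-4-(methoxymethoxy)-6-{[5-(methoxymethoxy)-2,2-dimethyl-2H-chromen-7-yl]oxy}-2-(prop-2-enyl)phenol
Conditions: N,N-diethylaniline, 190 °C, sealed tube, argon
Reagents that add atoms: none
Why: Aromatic Claisen rearrangement ([3,3]-sigmatropic shift, then tautomerisation of the dienone), in which the only unsubstituted ortho position is the one next to the methoxy group (the other ortho carbon carries the aryloxy group, the para carbon the acetal), so the allyl group lands where the prenyl group belongs and the ring-B phenol is freed without a deprotection.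

Step 9
Reactants: 15 3-methoxy-4-(methoxymethoxy)-6-{[5-(methoxymethoxy)-2,2-dimethyl-2H-chromen-7-yl]oxy}-2-(prop-2-enyl)phenol; 16 2-methylbut-2-ene
Product: 17 3-methoxy-4-(methoxymethoxy)-6-{[5-(methoxymethoxy)-2,2-dimethyl-2H-chromen-7-yl]oxy}-2-(3-methylbut-2-enyl)phenol
Conditions: second-generation Grubbs catalyst (5 mol%), 2-methylbut-2-ene (excess), CH2Cl2, 40 °C
Reagents that add atoms: 2-methylbut-2-ene (compound 16), CC=C(C)C
Why: Olefin cross-metathesis of the terminal allyl group with excess 2-methylbut-2-ene, driven by loss of propene, turns allyl into prenyl, while the chromene alkene (cis-disubstituted next to a quaternary carbon) and the trisubstituted product are too hindered to react.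

Step 10
Reactants: 17 3-methoxy-4-(methoxymethoxy)-6-{[5-(methoxymethoxy)-2,2-dimethyl-2H-chromen-7-yl]oxy}-2-(3-methylbut-2-enyl)phenol
Product: 19 6-{[6-iodo-5-(methoxymethoxy)-2,2-dimethyl-2H-chromen-7-yl]oxy}-3-methoxy-4-(methoxymethoxy)-2-(3-methylbut-2-enyl)phenol, via dilithio species 18 (not isolated)
Conditions: n-BuLi (2.3 equiv), THF, −78 → 0 °C; then I2, −78 °C
Reagents that add atoms: iodine, II
Why: Directed ortho-metalation, in which the first equivalent of base forms the ring-B lithium phenoxide and so deactivates that ring towards C–H lithiation, and the second removes the C-6 hydrogen of ring A, the one site flanked by the chelating acetal and a second oxygen on a neutral ring (C-8 has no acetal neighbour), after which iodine traps the aryllithium.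

Step 11
Reactants: 19 6-{[6-iodo-5-(methoxymethoxy)-2,2-dimethyl-2H-chromen-7-yl]oxy}-3-methoxy-4-(methoxymethoxy)-2-(3-methylbut-2-enyl)phenol; 20 carbon monoxide
Product: 21 garcinisidone B bis(methoxymethyl) ether (MOM on the ring-A 5-oxygen and on the ring-B hydroxyl)
Conditions: Pd(OAc)2 (10 mol%), Xantphos (15 mol%), K2CO3, CO (1 atm), 1,4-dioxane (0.01 M), 90 °C
Reagents that add atoms: carbon monoxide (compound 20), [C-]#[O+]
Why: Pd(0) adds oxidatively to the C6–I bond of ring A, CO inserts to give an aroyl–palladium(II) species, and the ring-B phenoxide ortho to the prenyl group captures it (coordination and C–O reductive elimination, or direct acyl substitution), releasing the lactone and Pd(0). The closest known reaction type is the palladium-catalysed intramolecular aryloxycarbonylation (carbonylative lactonisation) of aryl halides that carry a pendant phenol. The seven-membered dioxepinone closes by attack of the phenoxide oxygen on the exocyclic acyl carbon (7-exo-trig acyl substitution), the diaryl ether hinge holding that oxygen close to the metal. No stereocentre is formed and the product is achiral. The step needs chemoselectivity for intramolecular capture over hydrodeiodination, intermolecular ester formation and Heck insertion, which the CO atmosphere (fast insertion), high dilution, a wide-bite-angle ligand that favours acyl C–O elimination, and the hindered, remote nature of both alkenes should secure. An aroyl–palladium is used because the acyl carbon, flanked by the acetal and the aryloxy group, would be hard to activate as a free 2,6-dioxygenated benzoic acid.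

Step 12
Reactants: 21 garcinisidone B bis(methoxymethyl) ether
Product: 22 garcinisidone B
Conditions: 3 M aq. HCl, THF/i-PrOH, 40 °C
Reagents that add atoms: none
Why: Acid-catalysed hydrolysis of the two aryl methoxymethyl acetals (the one ortho to the lactone carbonyl is especially labile) under dilute acid in a hindered alcohol, conditions that should spare the aryl ester, the chromene and the prenyl group, which no longer has a free ortho phenol to cyclise onto it.

Compound list
1 | 5-bromoresorcinol | Oc1cc(O)cc(Br)c1 | starting material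
2 | 3-methylbut-2-enal | CC(C)=CC=O | starting material
3 | 7-bromo-2,2-dimethyl-2H-chromen-5-ol | Oc1cc(Br)cc2OC(C)(C)C=Cc12 | intermediate
4 | 7-bromo-5-(methoxymethoxy)-2,2-dimethyl-2H-chromene | COCOc1cc(Br)cc2OC(C)(C)C=Cc12 | intermediate
5 | 6-bromovanillin (2-bromo-4-hydroxy-5-methoxybenzaldehyde) | COc1cc(C=O)c(Br)cc1O | starting material
6 | 2-bromo-5-methoxy-4-(methoxymethoxy)benzaldehyde | COc1cc(C=O)c(Br)cc1OCOC | intermediate
7 | 2-bromo-5-methoxy-4-(methoxymethoxy)phenyl formate | COc1cc(OC=O)c(Br)cc1OCOC | intermediate (not isolated)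
8 | 2-bromo-5-methoxy-4-(methoxymethoxy)phenol | COc1cc(O)c(Br)cc1OCOC | intermediate
9 | allyl bromide (3-bromoprop-1-ene) | C=CCBr | starting material
10 | 1-bromo-4-methoxy-5-(methoxymethoxy)-2-(prop-2-enyloxy)benzene | COc1cc(OCC=C)c(Br)cc1OCOC | intermediate
11 | [4-methoxy-5-(methoxymethoxy)-2-(prop-2-enyloxy)phenyl]lithium | COc1cc(OCC=C)c([Li])cc1OCOC | intermediate (not isolated)
12 | lithium trimethoxy[4-methoxy-5-(methoxymethoxy)-2-(prop-2-enyloxy)phenyl]borate | [Li+].COc1cc(OCC=C)c([B-](OC)(OC)OC)cc1OCOC | intermediate (not isolated)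
13 | 4-methoxy-5-(methoxymethoxy)-2-(prop-2-enyloxy)phenol | COc1cc(OCC=C)c(O)cc1OCOC | intermediate
14 | 7-[4-methoxy-5-(methoxymethoxy)-2-(prop-2-enyloxy)phenoxy]-5-(methoxymethoxy)-2,2-dimethyl-2H-chromene | COc1cc(OCC=C)c(Oc2cc(OCOC)c3C=CC(C)(C)Oc3c2)cc1OCOC | intermediate
15 | 3-methoxy-4-(methoxymethoxy)-6-{[5-(methoxymethoxy)-2,2-dimethyl-2H-chromen-7-yl]oxy}-2-(prop-2-enyl)phenol | COc1c(CC=C)c(O)c(Oc2cc(OCOC)c3C=CC(C)(C)Oc3c2)cc1OCOC | intermediate
16 | 2-methylbut-2-ene | CC=C(C)C | starting material
17 | 3-methoxy-4-(methoxymethoxy)-6-{[5-(methoxymethoxy)-2,2-dimethyl-2H-chromen-7-yl]oxy}-2-(3-methylbut-2-enyl)phenol | COc1c(CC=C(C)C)c(O)c(Oc2cc(OCOC)c3C=CC(C)(C)Oc3c2)cc1OCOC | intermediate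
18 | dilithio derivative of 17 (lithium phenoxide on ring B, lithium at ring-A C-6) | COc1c(CC=C(C)C)c(O[Li])c(Oc2cc3OC(C)(C)C=Cc3c(OCOC)c2[Li])cc1OCOC | intermediate (not isolated)
19 | 6-{[6-iodo-5-(methoxymethoxy)-2,2-dimethyl-2H-chromen-7-yl]oxy}-3-methoxy-4-(methoxymethoxy)-2-(3-methylbut-2-enyl)phenol | Ic1c(OCOC)c2C=CC(C)(C)Oc2cc1Oc1cc(OCOC)c(OC)c(CC=C(C)C)c1O | intermediate
20 | carbon monoxide | [C-]#[O+] | starting material
21 | garcinisidone B bis(methoxymethyl) ether | COCOc1c2C=CC(C)(C)Oc2cc2Oc3cc(OCOC)c(OC)c(CC=C(C)C)c3OC(=O)c12 | intermediate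
22 | garcinisidone B | COc1c(O)cc2c(c1CC=C(C)C)OC(=O)c1c(cc3c(c1O)C=CC(C)(C)O3)O2 | target

Total step count: 12.
Longest linear sequence: 10 steps (steps 3–12, from 6-bromovanillin 5 to 22). Ring A is made in two steps (steps 1–2) and joins at step 7.

Steps most likely to fail

1. Step 11 (carbonylative ring closure). Oxidative addition and CO insertion at an aryl iodide with two ortho oxygen substituents may be slow, so that hydrodeiodination or intermolecular ester formation overtakes the closure. Fallback: set out from 17. The dilithio species 18 of step 10 is quenched with carbon dioxide instead of iodine, which should give 7-[2-hydroxy-4-methoxy-5-(methoxymethoxy)-3-(3-methylbut-2-enyl)phenoxy]-5-(methoxymethoxy)-2,2-dimethyl-2H-chromene-6-carboxylic acid F1. Dehydrative lactonisation of this hydroxy acid under high dilution (EDC·HCl, DMAP, CH2Cl2; Steglich-type esterification) would then close the same ring and return to the route at 21.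

2. Step 10 (metalation and iodination). Deprotonation may occur at a competing carbon: the ring-B C–H between the acetal and the aryloxy oxygen, ring-A C-8, or the benzylic CH2 of the prenyl group. That would give mixtures of iodides. Fallback: set out from 10 and replace the ring-B acetal by a bulky, non-chelating silyl ether, so that ring A holds the only acetal-flanked C–H. 2 M HCl in MeOH should cleave the acetal to 5-bromo-2-methoxy-4-(prop-2-enyloxy)phenol F2, and TIPSCl/imidazole should give [5-bromo-2-methoxy-4-(prop-2-enyloxy)phenoxy]tri(propan-2-yl)silane F3. The main sequence is then repeated on the silyl series. Bromine–lithium exchange gives the aryllithium F4, B(OMe)3 gives the lithium arylborate F5, and oxidation with NaBO3 gives 4-methoxy-2-(prop-2-enyloxy)-5-[tri(propan-2-yl)silyloxy]phenol F6. Copper-catalysed coupling with 4 (K3PO4 as base, to spare the silyl ether) gives the silyl diaryl ether F7. Claisen rearrangement gives the silyl allylphenol F8, and cross-metathesis gives the silyl prenylphenol F9. n-BuLi gives the dilithio species F10, and iodine gives the silyl aryl iodide F11. Carbonylative closure as in step 11 gives the silyl/MOM-protected lactone F12. TBAF/AcOH releases the ring-B phenol, 5-O-(methoxymethyl)garcinisidone B F13, and the acid of step 12 then gives 22, where the fallback rejoins the route.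

3. Step 1 (chromene annulation). The C–C bond may form at C-4/C-6 of the bromoresorcinol (next to bromine) instead of C-2, giving the regioisomeric 5-bromo-7-hydroxychromene, or the condensation may stall. Fallback: set out from 2 and use a symmetrical phenol, so that only one chromene can form. Condensation of 2 with an excess of phloroglucinol F14 (ethylenediammonium diacetate, toluene) should give 2,2-dimethyl-2H-chromene-5,7-diol F15. Silylation with TIPSCl/imidazole at the less hindered 7-hydroxyl (the 5-hydroxyl is crowded by the peri C-4–H) should give 2,2-dimethyl-7-[tri(propan-2-yl)silyloxy]-2H-chromen-5-ol F16. MOMCl/i-Pr2NEt gives 5-(methoxymethoxy)-2,2-dimethyl-7-[tri(propan-2-yl)silyloxy]-2H-chromene F17, and TBAF releases 5-(methoxymethoxy)-2,2-dimethyl-2H-chromen-7-ol F18. Copper-catalysed coupling of F18 with aryl bromide 10 (the coupling roles exchanged; CuI, picolinic acid, K3PO4, DMSO, 100 °C) returns to the route at 14.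

Further compounds
F1 | step 11 | 7-[2-hydroxy-4-methoxy-5-(methoxymethoxy)-3-(3-methylbut-2-enyl)phenoxy]-5-(methoxymethoxy)-2,2-dimethyl-2H-chromene-6-carboxylic acid | OC(=O)c1c(OCOC)c2C=CC(C)(C)Oc2cc1Oc1cc(OCOC)c(OC)c(CC=C(C)C)c1O
F2 | step 10 | 5-bromo-2-methoxy-4-(prop-2-enyloxy)phenol | COc1cc(OCC=C)c(Br)cc1O
F3 | step 10 | [5-bromo-2-methoxy-4-(prop-2-enyloxy)phenoxy]tri(propan-2-yl)silane | COc1cc(OCC=C)c(Br)cc1O[Si](C(C)C)(C(C)C)C(C)C
F4 | step 10 | aryllithium from F3 | COc1cc(OCC=C)c([Li])cc1O[Si](C(C)C)(C(C)C)C(C)C
F5 | step 10 | lithium arylborate from F4 | [Li+].COc1cc(OCC=C)c([B-](OC)(OC)OC)cc1O[Si](C(C)C)(C(C)C)C(C)C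
F6 | step 10 | 4-methoxy-2-(prop-2-enyloxy)-5-[tri(propan-2-yl)silyloxy]phenol | COc1cc(OCC=C)c(O)cc1O[Si](C(C)C)(C(C)C)C(C)C
F7 | step 10 | silyl diaryl ether (TIPS analogue of 14) | COc1cc(OCC=C)c(Oc2cc(OCOC)c3C=CC(C)(C)Oc3c2)cc1O[Si](C(C)C)(C(C)C)C(C)C
F8 | step 10 | silyl allylphenol (TIPS analogue of 15) | COc1c(CC=C)c(O)c(Oc2cc(OCOC)c3C=CC(C)(C)Oc3c2)cc1O[Si](C(C)C)(C(C)C)C(C)C
F9 | step 10 | silyl prenylphenol (TIPS analogue of 17) | COc1c(CC=C(C)C)c(O)c(Oc2cc(OCOC)c3C=CC(C)(C)Oc3c2)cc1O[Si](C(C)C)(C(C)C)C(C)C
F10 | step 10 | dilithio species from F9 | COc1c(CC=C(C)C)c(O[Li])c(Oc2cc3OC(C)(C)C=Cc3c(OCOC)c2[Li])cc1O[Si](C(C)C)(C(C)C)C(C)C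
F11 | step 10 | silyl aryl iodide (TIPS analogue of 19) | COc1c(CC=C(C)C)c(O)c(Oc2cc3OC(C)(C)C=Cc3c(OCOC)c2I)cc1O[Si](C(C)C)(C(C)C)C(C)C
F12 | step 10 | silyl/MOM-protected lactone (TIPS analogue of 21) | COCOc1c2C=CC(C)(C)Oc2cc2Oc3cc(O[Si](C(C)C)(C(C)C)C(C)C)c(OC)c(CC=C(C)C)c3OC(=O)c12
F13 | step 10 | 5-O-(methoxymethyl)garcinisidone B | COCOc1c2C=CC(C)(C)Oc2cc2Oc3cc(O)c(OC)c(CC=C(C)C)c3OC(=O)c12
F14 | step 1 | phloroglucinol | Oc1cc(O)cc(O)c1
F15 | step 1 | 2,2-dimethyl-2H-chromene-5,7-diol | Oc1cc(O)c2C=CC(C)(C)Oc2c1
F16 | step 1 | 2,2-dimethyl-7-[tri(propan-2-yl)silyloxy]-2H-chromen-5-ol | CC(C)[Si](Oc1cc(O)c2C=CC(C)(C)Oc2c1)(C(C)C)C(C)C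
F17 | step 1 | 5-(methoxymethoxy)-2,2-dimethyl-7-[tri(propan-2-yl)silyloxy]-2H-chromene | COCOc1cc(O[Si](C(C)C)(C(C)C)C(C)C)cc2OC(C)(C)C=Cc12
F18 | step 1 | 5-(methoxymethoxy)-2,2-dimethyl-2H-chromen-7-ol | COCOc1cc(O)cc2OC(C)(C)C=Cc12
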